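The readings were generated by integration on assumed constants, noise included.

A small charge of incoming ligand, 0.220 M, meets starting complex at 0.20 M; two exchanges on every starting complex need 0.400 M, more than is charged, so incoming ligand is the limiting reagent. What matters at the end is the split between complex with two exchanged and over-reaction product.

| setting | teal | red | amber | grey | south-east | south | north | east |
|---|---|---|---|---|---|---|---|---|
| starting complex | 0.20 M | 0.10 M | 0.40 M | 0.20 M | 0.20 M | 0.20 M | 0.20 M (fed, over 2.5 h) | 0.20 M |
| incoming ligand | 0.22 M | 0.22 M | 0.22 M | 0.11 M | 0.220 M (in portions, 2, over 2.5 h) | 0.220 M (fed, over 2.5 h) | 0.220 M | 0.220 M |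
| remark | run made earlier | run made earlier | run made earlier | run made earlier | first portion at the start, last at 2.5 h | all else is in the flask from the start; the feed brings no volume worth counting | all else is in the flask from the start; the feed brings no volume worth counting | everything together at the start |
| time |  |  |  |  | 6.0 h | 6.0 h | 6.0 h | 6.0 h |

| run | time / h | complex with two exchanged / % | over-reaction product / % |
|---|---|---|---|
| teal | 0.417 | 14.1 | 2.0 |
| teal | 1.33 | 11.2 | 6.5 |
| teal | 2.00 | 9.5 | 8.5 |
| teal | 3.00 | 7.7 | 11.6 |
| teal | 5.00 | 5.1 | 15.4 |
| teal | 6.00 | 5.1 | 16.3 |
| red | 0.417 | 25.0 | 4.7 |
| red | 1.33 | 19.0 | 13.6 |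
| red | 2.00 | 15.3 | 18.7 |
| red | 3.00 | 12.4 | 23.6 |
| red | 5.00 | 8.4 | 31.0 |
| red | 6.00 | 7.4 | 33.2 |
| amber | 1.00 | 6.4 | 2.2 |
| amber | 2.00 | 4.7 | 3.5 |
| amber | 3.00 | 4.0 | 5.2 |
| amber | 4.00 | 3.9 | 6.0 |
| amber | 5.00 | 3.1 | 6.4 |
| amber | 6.00 | 2.8 | 6.6 |
| grey | 0.500 | 7.6 | 0.8 |
| grey | 1.50 | 6.5 | 1.6 |
| grey | 3.00 | 5.5 | 2.9 |
| grey | 4.00 | 5.4 | 3.5 |
| grey | 6.00 | 4.9 | 4.7 |

(standard deviation of a reading: 0.3 percentage points)

- steps that have been proposed: starting complex + incoming ligand <-> leaving ligand + complex with one exchanged; complex with one exchanged + incoming ligand <-> leaving ligand + complex with two exchanged; complex with two exchanged + incoming ligand -> over-reaction product; leaving ligand + complex with two exchanged -> side product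

1. the flask with the highest share of complex with two exchanged in complex with two exchanged plus over-reaction product ("all alike" if they lie within 1.5 percentage points) (south-east / south / north / east / all alike)
2. share of complex with two exchanged in complex with two exchanged plus over-reaction product at the end, south-east
3. share of complex with two exchanged in complex with two exchanged plus over-reaction product at the end, south
4. share of complex with two exchanged in complex with two exchanged plus over-reaction product at the end, north
5. share of complex with two exchanged in complex with two exchanged plus over-reaction product at the end, east

1. I start with the main step alone: both exchanges and no further reaction. Complex with two exchanged is then the one product of the pair, and the share stands at 100%.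

2. I add the over-reaction. In teal, over-reaction product gained per hour, divided by the mean complex with two exchanged standing, reads 0.305 /h between the first and fifth readings. This reading is the over-reaction rate, a mean over that span, which I use like a pseudo-first-order constant at teal's ligand level. The teal share reads 23.8% at 6.00 h, and east has the same charges as teal.

3. I add the ligand supply. Grey, with half of teal's ligand, reads 0.113 /h, lower than teal.

4. I reckon south-east. Its first portion, 0.110 M, matches grey's charge, so grey's rate over 2.5 h gives 1.86% over-reaction product. After the last portion I follow teal for 3.50 h, taking complex with two exchanged from teal's readings, falling from 14.1% to 6.40%. That reckons the over-reaction product at 12.8%, so my share is 33.4%.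

5. The forecast names south-east and gives 32% for south-east, 30% for south, 21% for north and 23% for east, on the ground that “early ligand starvation suppresses it”. Its south-east figure differs slightly from my 33.4%.

6. The flasks give 32.4% for south-east, 30.3% for south, 23.1% for north and 22.3% for east, so south-east stands highest, as forecast.

    starting complex + incoming ligand ⇌ leaving ligand + complex with one exchanged (K = 0.350, k = 0.290 /M/min)
    complex with one exchanged + incoming ligand ⇌ leaving ligand + complex with two exchanged (K = 0.710, k = 1.70 /M/min)
    complex with two exchanged + incoming ligand → over-reaction product (k = 0.0620 /M/min)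
    leaving ligand + complex with two exchanged → side product (k = 0.0130 /M/min)

South-east's share has moved by 5 points at an incoming ligand charge of 0.192 M or 0.255 M. I carry teal's 0.305 /h on to a reading of south-east at 10.0 h. Starting from 13.2% at 6.00 h, with complex with two exchanged falling to 3.59%, it gives 19.3% over-reaction product and a share of 15.7%. That flask holds 17.8% over-reaction product, and its share is 16.8%.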